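**Retrosynthetic overview**

1. Target ⇐ tertiary allylic alcohol; the hydroperoxide is put on last by acid-catalysed perhydrolysis, after every reductant- or base-sensitive step.
2. γ-Lactone and eight-membered ring ⇐ bicyclo[3.3.1]nonane-2,4,9-trione (type A PPAP core): exo-hydroxylation of the C3 enolate, C3–O→C9 hemiketal, retro-Claisen of C1–C9 (the presumed biogenetic ring expansion).
3. Bicyclo[3.3.1] core ⇐ symmetric dearomatised 2,6-diisobutyryl-4,4-dialkyl trione: one of two equivalent acyl-bearing carbons (C1) closes onto the tertiary δ-carbon (C8) of a Z,E-dienone side chain; the "twin" 3-acyl later leaves.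
4. Dearomatised trione ⇐ 2,4-diisobutyryl-6-prenylphloroglucinol (from phloroglucinol) + the triflate of an (R)-lavandulol-derived hydroxy-dienone, whose Z-alkene is fixed through a temporary dihydropyranone (RCM).
5. Ring order: dihydropyranone (temporary, reopened) → carbocycle B on the dearomatised phloroglucinol ring → γ-lactone with simultaneous opening to the eight-membered ring.

Assumptions: (R)-(−)-lavandulol is bought enantiopure; the epimerisable C1–H of the final β-diketone settles in the drawn configuration on work-up. Positions are given in PPAP numbering (C1 acyl bridgehead, C5 prenyl bridgehead, C9 bridging carbonyl, C8 quaternary Me/chain carbon).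

**Route**

Step 1
Reactants: 1 phloroglucinol
Product: 2 2,4-diisobutyrylphloroglucinol
Conditions: i-PrCOCl (2.2 equiv), AlCl3 (4 equiv), PhNO2–CS2, 60 °C; aq. HCl
Reagents that add atoms: isobutyryl chloride, CC(C)C(Cl)=O
Why: Friedel–Crafts acylation occurs twice on the electron-rich ring and stops (two acyl groups deactivate the last position), giving a symmetric diketone whose second isobutyryl group later serves as a removable twin.

Step 2
Reactants: 2 2,4-diisobutyrylphloroglucinol
Product: 3 2,4-diisobutyryl-6-prenylphloroglucinol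
Conditions: prenyl bromide (1.05 equiv), 10% aq. KOH, 0 °C
Reagents that add atoms: prenyl bromide, CC(C)=CCBr
Why: C-alkylation (SN2) of the acylphloroglucinol phenoxide in water, where hydrogen bonding to oxygen favours attack through carbon, at the only unsubstituted ring position.

Step 3
Reactants: 4 (R)-(−)-lavandulol
Product: 5 (R)-lavandulyl acrylate
Conditions: acryloyl chloride, Et3N, DMAP (cat.), CH2Cl2, 0 °C
Reagents that add atoms: acryloyl chloride, C=CC(Cl)=O
Why: Standard O-acylation (esterification) of the primary alcohol; the stereocentre (future C7) is not involved.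

Step 4
Reactants: 5 (R)-lavandulyl acrylate
Product: 6 (5R)-4-methyl-5-prenyl-5,6-dihydro-2H-pyran-2-one
Conditions: Hoveyda–Grubbs II (5 mol%), toluene (5 mM), 80 °C
Reagents that add atoms: none
Why: Ring-closing metathesis of the acrylate with the 1,1-disubstituted alkene gives the six-membered unsaturated lactone (ethene lost), which locks the trisubstituted alkene with the carbonyl cis to the stereocentre; the prenyl alkene, which could only give a seven-membered ring, reacts much more slowly.

Step 5
Reactants: 6 (5R)-4-methyl-5-prenyl-5,6-dihydro-2H-pyran-2-one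
Product: 8 (3E,5Z,7R)-7-(hydroxymethyl)-6,10-dimethylundeca-3,5,9-trien-2-one, via lactol 7 (not isolated)
Conditions: DIBAL-H (1.1 equiv), CH2Cl2, −78 °C; then Ph3P=CHC(O)Me (1.5 equiv), −78 → 23 °C; Rochelle salt
Reagents that add atoms: 1-(triphenylphosphoranylidene)propan-2-one, CC(=O)C=P(c1ccccc1)(c1ccccc1)c1ccccc1
Why: DIBAL half-reduction gives the lactol, whose open hydroxy-enal form undergoes E-selective Wittig olefination with the stabilised ylide; the Z-geometry of the trisubstituted alkene is inherited from the ring and the stereocentre is untouched.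

Step 6
Reactants: 8 (3E,5Z,7R)-7-(hydroxymethyl)-6,10-dimethylundeca-3,5,9-trien-2-one; 3 2,4-diisobutyryl-6-prenylphloroglucinol
Product: 11 4-hydroxy-1,3-diisobutyryl-8-methyl-8-[(2E)-4-oxopent-2-en-1-yl]-5,7-diprenylbicyclo[3.3.1]non-3-ene-2,9-dione (hyperforin configuration at C1/C5/C7/C8), via triflate 9 (not isolated), via dearomatised trione 10 (not isolated)
Conditions: 8: Tf2O, polymer-bound 2,6-di-tert-butylpyridine, CH2Cl2, −78 °C, cold filtration; filtrate into 3 + LiHMDS (2.0 equiv), THF–toluene, −78 → 0 °C; then 60 °C; aq. NH4Cl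
Reagents that add atoms: none
Why: Proposed new method: the dilithium phenoxide of 3 is C-alkylated by the primary triflate at its only alkyl-bearing carbon (SN2, alkylative dearomatisation) to give symmetric 10 in which C5 is not yet stereogenic, and on warming one of the two equivalent acyl-bearing enolate carbons adds in a vinylogous (1,6) Michael reaction to the tertiary δ-carbon C8 of the dienone (the C1→C8 closure of PPAP biosynthesis, the dienolate being quenched by the remaining enol OH so that the charge rests on the 3-acyl triketone), where A(1,3) strain of the Z-alkene holds C7–H in the dienone plane so that C1 adds to the face carrying C6 with the C7-prenyl anti to the new bond (C8: methyl axial, chain equatorial) and the chair over the twist-boat transition state decides which acyl carbon attacks (fixing C5 and C1); the closest known reaction types are the alkylative dearomatisation–annulation of acylphloroglucinols with bis-electrophiles and group-selective cyclisations of symmetric cyclohexadiene nucleophiles onto a chiral side chain.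

Step 7
Reactants: 11 bicyclic enone
Product: 12 4-hydroxy-8-[(2E)-4-hydroxy-4-methylpent-2-en-1-yl]-1,3-diisobutyryl-8-methyl-5,7-diprenylbicyclo[3.3.1]non-3-ene-2,9-dione
Conditions: MeMgBr (3 equiv), CeCl3 (3 equiv), THF, −78 °C; aq. NH4Cl
Reagents that add atoms: methylmagnesium bromide, C[Mg]Br
Why: Organocerium (Imamoto) 1,2-addition to the unhindered methyl enone after the acidic triketone has been deprotonated, while the C9 and acyl ketones (flanked by quaternary carbons) stay untouched; removing the enone carbonyl here also rules out retro-Michael ring opening in the later basic steps.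

Step 8
Reactants: 12 tertiary alcohol
Product: 13 8-[(2E)-4-hydroxy-4-methylpent-2-en-1-yl]-1,3-diisobutyryl-8-methyl-3,5,7-triprenylbicyclo[3.3.1]nonane-2,4,9-trione (3-prenyl exo)
Conditions: Pd(PPh3)4 (5 mol%), prenyl methyl carbonate (1.2 equiv), THF, 23 °C
Reagents that add atoms: prenyl methyl carbonate, COC(=O)OCC=C(C)C
Why: Tsuji–Trost C-allylation of the acidic 2-acyl-1,3-dione at the less hindered terminus of the π-prenyl-Pd complex (O-allylation is reversible and funnels to carbon), the electrophile entering C3 from the exo face; this centre is reset in step 9.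

Step 9
Reactants: 13 3-acyl-3-prenyl tetraketone
Product: 16 the target's tertiary alcohol (OH in place of OOH), via deacylated enolate 14 (not isolated), via hemiketal 15 (not isolated)
Conditions: NaOMe (1.05 equiv), THF, −20 °C; then 2-(phenylsulfonyl)-3-phenyloxaziridine (1.1 equiv), −78 → 23 °C; aq. NH4Cl
Reagents that add atoms: 2-(phenylsulfonyl)-3-phenyloxaziridine, O=S(=O)(N1OC1c1ccccc1)c1ccccc1
Why: Proposed new method: methoxide removes the more exposed 3-isobutyryl group by retro-Claisen (the expelled C3 enolate is a β-diketone anion, whereas loss of the 1-acyl would need a bridgehead carbanion), the Davis oxaziridine hydroxylates this enolate from the exo face (anti to ring B), the exo 3-alkoxide adds to the C9 ketone and the hemiketal alkoxide cleaves C1–C9 (retro-Claisen, C1 leaving as the acyl-stabilised β-diketone enolate) to give the γ-lactone and the eight-membered ring, with C3 fixed by the bicycle and C1 set by thermodynamic protonation; the closest known chemistry is oxaziridine α-hydroxylation of β-dicarbonyl enolates and the oxidative hemiketalisation/retro-Claisen degradation of hyperforin-type PPAPs.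

Step 10
Reactants: 16 tertiary allylic alcohol
Product: 17 CNP0545483.1 (target)
Conditions: 50% aq. H2O2 (excess), TsOH·H2O (10 mol%), Et2O, 0 °C
Reagents that add atoms: hydrogen peroxide, OO
Why: Acid-catalysed perhydrolysis (SN1) of the tertiary allylic alcohol, the allyl cation being captured by H2O2 at its tertiary terminus with the E-alkene retained, under acid too weak to protonate the prenyl alkenes.

**Compound list**

1 | phloroglucinol | Oc1cc(O)cc(O)c1 | starting material
2 | 2,4-diisobutyrylphloroglucinol | CC(C)C(=O)c1c(O)cc(O)c(C(=O)C(C)C)c1O | intermediate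
3 | 2,4-diisobutyryl-6-prenylphloroglucinol | CC(C)C(=O)c1c(O)c(CC=C(C)C)c(O)c(C(=O)C(C)C)c1O | intermediate
4 | (R)-(−)-lavandulol, (2R)-5-methyl-2-(prop-1-en-2-yl)hex-4-en-1-ol | CC(C)=CC[C@H](C(C)=C)CO | starting material
5 | (R)-lavandulyl acrylate | CC(C)=CC[C@H](C(C)=C)COC(=O)C=C | intermediate
6 | (5R)-4-methyl-5-(3-methylbut-2-en-1-yl)-5,6-dihydro-2H-pyran-2-one | CC(C)=CC[C@H]1COC(=O)C=C1C | intermediate
7 | (5R)-4-methyl-5-prenyl-5,6-dihydro-2H-pyran-2-ol (lactol, anomeric mixture, formed in situ) | CC(C)=CC[C@H]1COC(O)C=C1C | intermediate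
8 | (3E,5Z,7R)-7-(hydroxymethyl)-6,10-dimethylundeca-3,5,9-trien-2-one | CC(C)=CC[C@H](/C(C)=C\C=C\C(C)=O)CO | intermediate
9 | (2R,3Z,5E)-3-methyl-2-(3-methylbut-2-en-1-yl)-7-oxoocta-3,5-dien-1-yl triflate (formed in situ) | CC(C)=CC[C@H](/C(C)=C\C=C\C(C)=O)COS(=O)(=O)C(F)(F)F | intermediate
10 | 3,5-dihydroxy-2,6-diisobutyryl-4-[(2S,3Z,5E)-3-methyl-7-oxo-2-prenylocta-3,5-dien-1-yl]-4-prenylcyclohexa-2,5-dien-1-one (symmetric ring, ring C4 not stereogenic, formed in situ) | CC(C)=CC[C@H](/C(C)=C\C=C\C(C)=O)CC1(CC=C(C)C)C(O)=C(C(=O)C(C)C)C(=O)C(C(=O)C(C)C)=C1O | intermediate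
11 | 4-hydroxy-1,3-diisobutyryl-8-methyl-8-[(2E)-4-oxopent-2-en-1-yl]-5,7-diprenylbicyclo[3.3.1]non-3-ene-2,9-dione (7-prenyl equatorial, 8-methyl axial) | CC(C)C(=O)[C@]12C(=O)C(=C([C@](C1=O)(C[C@@H]([C@@]2(C)C/C=C/C(C)=O)CC=C(C)C)CC=C(C)C)O)C(=O)C(C)C | intermediate
12 | 4-hydroxy-8-[(2E)-4-hydroxy-4-methylpent-2-en-1-yl]-1,3-diisobutyryl-8-methyl-5,7-diprenylbicyclo[3.3.1]non-3-ene-2,9-dione | CC(C)C(=O)[C@]12C(=O)C(=C([C@](C1=O)(C[C@@H]([C@@]2(C)C/C=C/C(C)(C)O)CC=C(C)C)CC=C(C)C)O)C(=O)C(C)C | intermediate
13 | 8-[(2E)-4-hydroxy-4-methylpent-2-en-1-yl]-1,3-diisobutyryl-8-methyl-3,5,7-triprenylbicyclo[3.3.1]nonane-2,4,9-trione (3-prenyl exo, 3-acyl endo) | CC(C)C(=O)[C@]12C(=O)[C@@](CC=C(C)C)(C(=O)C(C)C)C(=O)[C@](C1=O)(C[C@@H]([C@@]2(C)C/C=C/C(C)(C)O)CC=C(C)C)CC=C(C)C | intermediate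
14 | 4-hydroxy-8-[(2E)-4-hydroxy-4-methylpent-2-en-1-yl]-1-isobutyryl-8-methyl-3,5,7-triprenylbicyclo[3.3.1]non-3-ene-2,9-dione (hyperforin analogue, formed in situ as its enolate) | CC(C)C(=O)[C@]12C(=O)C(CC=C(C)C)=C(O)[C@](C1=O)(C[C@@H]([C@@]2(C)C/C=C/C(C)(C)O)CC=C(C)C)CC=C(C)C | intermediate
15 | 3,9-epoxy-9-hydroxy hemiketal of 3-hydroxy-14 (3-O exo bridging to C9, formed in situ) | CC(C)C(=O)[C@]12C(=O)[C@]3(CC=C(C)C)O[C@@]1(O)[C@@](C3=O)(C[C@@H]([C@@]2(C)C/C=C/C(C)(C)O)CC=C(C)C)CC=C(C)C | intermediate
16 | tertiary alcohol corresponding to the target (side chain (2E)-4-hydroxy-4-methylpent-2-en-1-yl) | CC(C)=CC[C@H]1C[C@@]2(CC=C(C)C)C(=O)O[C@@](CC=C(C)C)(C(=O)[C@@H](C(=O)C(C)C)[C@]1(C)C/C=C/C(C)(C)O)C2=O | intermediate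
17 | CNP0545483.1 | CC(C)=CC[C@H]1C[C@@]2(CC=C(C)C)C(=O)O[C@@](CC=C(C)C)(C(=O)[C@@H](C(=O)C(C)C)[C@]1(C)C/C=C/C(C)(C)OO)C2=O | target

**Step count and risks**

Total step count: 10. Longest linear sequence: 8 steps (from 4, steps 3–10); the phloroglucinol branch contributes steps 1–2 before the union in step 6.

Most likely to fail:

Step 6 (union and ring B). O-alkylation or base-induced elimination of triflate 9 may outrun C-alkylation at the hindered prenyl-bearing carbon; elimination would also erode C7, and the acyl-bearing carbon is a weak Michael donor. Fallback: reverse the order in which C5 is substituted. Setting out from 2 and 8, the free aromatic CH of 2 is alkylated with 9 under the same lithium-phenoxide conditions to give the aromatic 2,4-diisobutyryl-6-[(2S,3Z,5E)-3-methyl-7-oxo-2-prenylocta-3,5-dien-1-yl]phloroglucinol F1 (unhindered carbon, rearomatisation-driven). The dearomatising event then becomes an easy Pd-catalysed C-prenylation (Pd(PPh3)4, prenyl methyl carbonate), which comes back to the route at 10, now isolated and cyclised to 11 by warming its lithium salt.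

Step 9 (deacylation/hydroxylation/ring expansion in one flask). Methoxide may attack the wrong carbonyl, or the oxaziridine may over-oxidise. Fallback: run the sequence stepwise with dioxygen as the oxidant, as in the natural degradation. Setting out from 13, K2CO3/MeOH deacylation gives 14, which is isolated; its potassium enolate under O2 gives the exo 3-hydroperoxy-2,4,9-trione F2; Me2S reduction gives hemiketal 15, isolated; DBU in THF then triggers the retro-Claisen and comes back at 16.

Step 10 (perhydrolysis). The acid may cyclise prenyl groups onto the β-diketone, or the allyl cation may be captured at the secondary terminus. Fallback: replace ionisation by a radical hydroperoxidation. Setting out from 16, Burgess dehydration gives the terminal 1,3-diene F3 (side chain (2E)-4-methylpenta-2,4-dien-1-yl); Co(thd)2/O2/Et3SiH (Mukaiyama–Isayama) adds H and OOSiEt3 across the terminal alkene to give the triethylsilyl peroxide F4; HF·pyridine removes silicon and comes back at 17.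

**Further compounds**

F1 | step 6 | 2,4-diisobutyryl-6-[(2S,3Z,5E)-3-methyl-7-oxo-2-prenylocta-3,5-dien-1-yl]phloroglucinol | CC(C)=CC[C@H](/C(C)=C\C=C\C(C)=O)Cc1c(O)c(C(=O)C(C)C)c(O)c(C(=O)C(C)C)c1O
F2 | step 9 | 3-hydroperoxy-8-[(2E)-4-hydroxy-4-methylpent-2-en-1-yl]-1-isobutyryl-8-methyl-3,5,7-triprenylbicyclo[3.3.1]nonane-2,4,9-trione (3-OOH exo) | CC(C)C(=O)[C@]12C(=O)[C@@](OO)(CC=C(C)C)C(=O)[C@](C1=O)(C[C@@H]([C@@]2(C)C/C=C/C(C)(C)O)CC=C(C)C)CC=C(C)C
F3 | step 10 | diene analogue of 16 with side chain (2E)-4-methylpenta-2,4-dien-1-yl | CC(C)=CC[C@H]1C[C@@]2(CC=C(C)C)C(=O)O[C@@](CC=C(C)C)(C(=O)[C@@H](C(=O)C(C)C)[C@]1(C)C/C=C/C(C)=C)C2=O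
F4 | step 10 | triethylsilyl peroxide of the target | CC(C)=CC[C@H]1C[C@@]2(CC=C(C)C)C(=O)O[C@@](CC=C(C)C)(C(=O)[C@@H](C(=O)C(C)C)[C@]1(C)C/C=C/C(C)(C)OO[Si](CC)(CC)CC)C2=O
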